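**Strategy.** The 2,3-dihydrofuran (O, C1–C4) is read as a rearranged 1-acyl-2-vinylcyclopropane: C1 is the carbonyl carbon, C2–C3–C4 the cyclopropane, C4 the donor carbon. A zerovalent-nickel Cloke–Wilson ring expansion of cyclopropyl ketone 18 cleaves C2–C4 and forms O–C4 with retention, so one operation delivers the oxygenated quaternary C4 and the C1=C2 enol ether. The precursor comes from enantioselective carbene transfer from a citramalate-derived diazoketone, which already carries C8, C10 and the butenolide, to a cheap diene. The ten-membered carbocycle is closed last by a vinylogous aldol–elimination that creates the ring-locked C5=C6 alkene.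

Key step: step 13

**Remarks on the chemistry**
- Atom numbers: C1 = enol-ether carbon on the ring O; C2 = ring CH=; C3 = ring CH2; C4 = O–C(CH3); C5 = exocyclic =CH; C6 = lactone O–C=; C7 = butenolide β-carbon; C8 = CH(OAc); C9 = CH2; C10 = C(OH)CH3; C11 = butenolide α-carbon; C12 = lactone C=O; C13 = CH2OAc; C14, C15 = methyls on C10, C4. The target is (4S,8S,10S,5E).
- Compounds 1, 6 and 17 are taken as commercially available.
- C2 of 18 and C1 of 20 and 21 form as epimer mixtures that converge later; their SMILES carry no descriptor at these atoms.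

**Route**

Step 1
Reactants: 1 4-(tert-butyldimethylsilyloxy)but-2-yn-1-ol
Product: 2 propargylic methyl carbonate
Conditions: ClCO2Me, pyridine, CH2Cl2, 0 °C
Reagents that add atoms: methyl chloroformate, COC(=O)Cl
Why: Acylation of the primary propargylic alcohol by the chloroformate (carbonate formation) installs the leaving group that the following carbonylation needs.

Step 2
Reactants: 2 propargylic methyl carbonate
Product: 3 methyl 2-(silyloxymethyl)buta-2,3-dienoate
Conditions: Pd(OAc)2 (2 mol%), PPh3 (8 mol%), CO (10 atm), MeOH, 50 °C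
Reagents that add atoms: carbon monoxide, [C-]#[O+]
Why: Tsuji carbonylation of a propargylic carbonate, in which SN2′ oxidative addition with loss of CO2 gives an allenylpalladium methoxide that inserts CO and collapses to the 2-substituted allenoate (future C6, C7, C11, C12, C13).

Step 3
Reactants: 3 allenoate
Product: 4 4-iodobutenolide
Conditions: I2, MeCN–H2O (15:1), 23 °C
Reagents that add atoms: iodine, II
Why: Iodolactonisation of a 2,3-allenoate, in which iodonium formation at the terminal C=C, attack of the ester carbonyl oxygen on the CH2 terminus and loss of the ester methyl as iodomethane give the β-iodobutenolide with iodine on C7.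

Step 4
Reactants: 4 4-iodobutenolide
Product: 5 4-(tributylstannyl)butenolide
Conditions: (Bu3Sn)2, Pd(PPh3)4 (5 mol%), toluene, 90 °C
Reagents that add atoms: hexabutylditin, CCCC[Sn](CCCC)(CCCC)[Sn](CCCC)(CCCC)CCCC
Why: Palladium-catalysed stannylation of the vinyl iodide (oxidative addition, Sn–Sn transmetalation, reductive elimination) makes C7 a nucleophile that should not expel the ring oxygen as a more polar vinylmetal could.

Step 5
Reactants: 6 (S)-citramalic acid
Product: 7 dioxolanone acid
Conditions: 2,2-dimethoxypropane, TsOH·H2O (cat.), 23 °C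
Reagents that add atoms: 2,2-dimethoxypropane, COC(C)(C)OC
Why: Acid-catalysed transacetalisation ties the tertiary hydroxyl and the adjacent carboxyl into the five-membered dioxolanone, which leaves only the CH2CO2H group (future C8) free and does not touch the C10 stereocentre taken from the chiral pool.

Step 6
Reactants: 7 dioxolanone acid; 5 4-(tributylstannyl)butenolide
Product: 9 C8 ketone (4-acylbutenolide), via acyl chloride 8 (not isolated)
Conditions: (COCl)2, DMF (cat.), CH2Cl2, 0 → 23 °C; then 5, Pd2(dba)3 (2.5 mol%), P(2-furyl)3, toluene, 60 °C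
Reagents that add atoms: none
Why: Stille acylation of the vinylstannane by the acid chloride forms the C7–C8 bond as a ketone under neutral conditions that the dioxolanone, silyl ether and butenolide tolerate.

Step 7
Reactants: 9 C8 ketone
Product: 10 (8S)-alcohol
Conditions: (R)-2-methyl-CBS-oxazaborolidine (20 mol%), BH3·SMe2, CH2Cl2, −40 °C
Reagents that add atoms: none
Why: Corey–Bakshi–Shibata reduction sets C8 under reagent control, since with the butenolide as the large and the CH2 group as the small substituent the (R)-catalyst should deliver hydride to the face that gives the (S)-carbinol, which is silylated without delay to forestall lactonisation onto the dioxolanone.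

Step 8
Reactants: 10 (8S)-alcohol
Product: 11 C8 silyl ether
Conditions: TBSCl, imidazole, DMF, 23 °C
Reagents that add atoms: tert-butyldimethylsilyl chloride, CC(C)(C)[Si](C)(C)Cl
Why: Imidazole-promoted silylation of the secondary allylic alcohol gives an ether that survives all steps up to the final deprotection.

Step 9
Reactants: 11 C8 silyl ether
Product: 12 tertiary α-hydroxy acid
Conditions: LiOH, THF–H2O (3:1), 0 °C; then 1 M HCl to pH 3
Reagents that add atoms: lithium hydroxide, [Li+].[OH-]
Why: Saponification of the dioxolanone, an activated ester that is cleaved at 0 °C with loss of acetone, frees the C1 acid and the C10 hydroxyl, any opened butenolide relactonising on acidification.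

Step 10
Reactants: 12 tertiary α-hydroxy acid
Product: 14 triethylsilyl-protected acid, via triethylsilyl ester 13 (not isolated)
Conditions: TESOTf, 2,6-lutidine, CH2Cl2, −40 → 0 °C; aqueous NaHCO3 work-up
Reagents that add atoms: triethylsilyl triflate, CC[Si](CC)(CC)OS(=O)(=O)C(F)(F)F
Why: Silyl triflate silylation protects the hindered tertiary alcohol, which would otherwise insert into the carbene of step 12, and the co-formed silyl ester is hydrolysed on aqueous work-up.

Step 11
Reactants: 14 triethylsilyl-protected acid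
Product: 16 diazoketone, via acyl chloride 15 (not isolated)
Conditions: 1-chloro-N,N,2-trimethylprop-1-en-1-amine, CH2Cl2, 0 °C; then CH2N2, Et2O, 0 °C
Reagents that add atoms: diazomethane, C=[N+]=[N-]
Why: Arndt–Eistert-type acylation of diazomethane by the acid chloride, which is made under neutral conditions so that the silyl ethers survive, gives the α-diazoketone that supplies C2.

Step 12
Reactants: 16 diazoketone; 17 (3E)-2-methylpenta-1,3-diene
Product: 18 vinylcyclopropyl ketone
Conditions: 17 (5 equiv), [Ru(MeCN)4((S)-Ph-pheox)]PF6 (3 mol%, divalent ruthenium), CH2Cl2, slow addition of 16, 23 °C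
Reagents that add atoms: none
Why: Ruthenium-carbene cyclopropanation takes place at the terminal 1,1-disubstituted alkene of the diene, and the chiral Ph-pheox ligand (its antipode if a trial shows the opposite preference) selects the alkene face and so fixes C4 as S under reagent control, while the C2 epimers that also form converge in step 13.

Step 13
Reactants: 18 vinylcyclopropyl ketone
Product: 19 2,3-dihydrofuran
Conditions: Ni(cod)2 (10 mol%), toluene, 23 °C
Reagents that add atoms: none
Why: Zerovalent nickel adds oxidatively to the C2–C4 bond of the vinylcyclopropane anti to the breaking bond, giving an η3-allylnickel enolate zwitterion, and the enolate oxygen then attacks the quaternary allyl terminus C4 anti to nickel and releases the catalyst. The closest known reaction type is the nickel-catalysed rearrangement of 1-acyl-2-vinylcyclopropanes to 2,3-dihydrofurans, a metal-mediated Cloke–Wilson rearrangement. The five-membered ring closes by O-alkylation of the enolate at the proximal allyl terminus, a 5-exo closure with respect to the allyl unit. No new stereocentre is created: C4 is carried over from 18 with net retention through two inversions, and the C2 stereocentre of 18 is erased in the enol ether. The step needs O- over C-alkylation, attack at C4 and not at the distal terminus (seven-membered ring), and closure faster than π–σ–π face exchange; the short enolate tether favours the five-membered ring, and the methyl-capped distal terminus, which has no CH2 end, slows η3–η1–η3 isomerisation.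

Step 14
Reactants: 19 2,3-dihydrofuran
Product: 20 C1 methyl ketal
Conditions: MeOH, PPTS (2 mol%), CH2Cl2, −20 °C; Et3N quench
Reagents that add atoms: methanol, CO
Why: Acid-catalysed addition of methanol to the enol ether (mixed ketal formation through the oxocarbenium ion) masks the ozone-sensitive C1=C2 bond, both C1 epimers being carried on.

Step 15
Reactants: 20 C1 methyl ketal
Product: 21 C5 aldehyde
Conditions: O3, CH2Cl2, pyridine, −78 °C; then Me2S
Reagents that add atoms: ozone, [O-][O+]=O
Why: Ozonolysis should cleave the electron-rich disubstituted propenyl alkene much faster than the tetrasubstituted, conjugated butenolide alkene and turns C5 into the aldehyde.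

Step 16
Reactants: 21 C5 aldehyde
Product: 24 silyl-protected macrocycle, via silyloxyfuran enol ether 22 (not isolated), via aldol silyl ether 23 (not isolated)
Conditions: TMSOTf (3 equiv), iPr2NEt (5 equiv), CH2Cl2 (0.002 M), −78 → 0 °C; then DBU, 23 °C
Reagents that add atoms: none
Why: Vinylogous Mukaiyama aldol reaction followed by E1cB elimination, in which silyl triflate and amine convert the butenolide into the 2-silyloxyfuran and the mixed ketal back into the enol ether, C6 of the furan adds to the silyl-activated C5 aldehyde to close the ten-membered carbocycle, and DBU then expels silanolate from C5, the bridged ring allowing only the C5=C6 geometry with C4 cis to C7 and erasing the C5 and C6 stereocentres of 23.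

Step 17
Reactants: 24 silyl-protected macrocycle
Product: 25 triol
Conditions: HF·pyridine, pyridine, THF, 0 → 23 °C
Reagents that add atoms: none
Why: Fluoride-mediated cleavage of the three silyl ethers under pyridine-buffered conditions that the enol ether and the enol lactone should tolerate.

Step 18
Reactants: 25 triol
Product: 26 target CNP0144020.1
Conditions: Ac2O, pyridine, DMAP (cat.), CH2Cl2, 0 °C
Reagents that add atoms: acetic anhydride, CC(=O)OC(C)=O
Why: Pyridine-mediated acetylation esterifies the primary C13 and secondary C8 hydroxyls, whereas the tertiary C10 hydroxyl does not react under these conditions.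

**Compound list**

1 | 4-[(tert-butyldimethylsilyl)oxy]but-2-yn-1-ol | CC(C)(C)[Si](C)(C)OCC#CCO | starting material
2 | 4-[(tert-butyldimethylsilyl)oxy]but-2-yn-1-yl methyl carbonate | COC(=O)OCC#CCO[Si](C)(C)C(C)(C)C | intermediate
3 | methyl 2-{[(tert-butyldimethylsilyl)oxy]methyl}buta-2,3-dienoate | COC(=O)C(CO[Si](C)(C)C(C)(C)C)=C=C | intermediate
4 | 3-{[(tert-butyldimethylsilyl)oxy]methyl}-4-iodofuran-2(5H)-one | O=C1OCC(I)=C1CO[Si](C)(C)C(C)(C)C | intermediate
5 | 3-{[(tert-butyldimethylsilyl)oxy]methyl}-4-(tributylstannyl)furan-2(5H)-one | O=C1OCC([Sn](CCCC)(CCCC)CCCC)=C1CO[Si](C)(C)C(C)(C)C | intermediate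
6 | (S)-citramalic acid, (2S)-2-hydroxy-2-methylbutanedioic acid | OC(=O)[C@@](C)(O)CC(=O)O | starting material
7 | 2-[(4S)-2,2,4-trimethyl-5-oxo-1,3-dioxolan-4-yl]acetic acid | O=C1[C@@](C)(OC(C)(C)O1)CC(=O)O | intermediate
8 | 2-[(4S)-2,2,4-trimethyl-5-oxo-1,3-dioxolan-4-yl]acetyl chloride (not isolated) | O=C1[C@@](C)(OC(C)(C)O1)CC(=O)Cl | intermediate
9 | (5S)-5-{2-[4-({[tert-butyldimethylsilyl]oxy}methyl)-5-oxo-2,5-dihydrofuran-3-yl]-2-oxoethyl}-2,2,5-trimethyl-1,3-dioxolan-4-one | O=C1[C@@](C)(OC(C)(C)O1)CC(=O)C1=C(CO[Si](C)(C)C(C)(C)C)C(=O)OC1 | intermediate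
10 | (5S)-5-{(2S)-2-hydroxy-2-[4-({[tert-butyldimethylsilyl]oxy}methyl)-5-oxo-2,5-dihydrofuran-3-yl]ethyl}-2,2,5-trimethyl-1,3-dioxolan-4-one | O=C1[C@@](C)(OC(C)(C)O1)C[C@@H](C1=C(CO[Si](C)(C)C(C)(C)C)C(=O)OC1)O | intermediate
11 | O-tert-butyldimethylsilyl ether of 10 at C8 | O=C1[C@@](C)(OC(C)(C)O1)C[C@@H](C1=C(CO[Si](C)(C)C(C)(C)C)C(=O)OC1)O[Si](C)(C)C(C)(C)C | intermediate
12 | (2S,4S)-4-[(tert-butyldimethylsilyl)oxy]-4-[4-({[tert-butyldimethylsilyl]oxy}methyl)-5-oxo-2,5-dihydrofuran-3-yl]-2-hydroxy-2-methylbutanoic acid | OC(=O)[C@@](C)(O)C[C@@H](C1=C(CO[Si](C)(C)C(C)(C)C)C(=O)OC1)O[Si](C)(C)C(C)(C)C | intermediate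
13 | triethylsilyl ester of 14 (not isolated) | CC[Si](CC)(CC)OC(=O)[C@@](C)(O[Si](CC)(CC)CC)C[C@@H](C1=C(CO[Si](C)(C)C(C)(C)C)C(=O)OC1)O[Si](C)(C)C(C)(C)C | intermediate
14 | (2S,4S)-4-[(tert-butyldimethylsilyl)oxy]-4-[4-({[tert-butyldimethylsilyl]oxy}methyl)-5-oxo-2,5-dihydrofuran-3-yl]-2-methyl-2-[(triethylsilyl)oxy]butanoic acid | OC(=O)[C@@](C)(O[Si](CC)(CC)CC)C[C@@H](C1=C(CO[Si](C)(C)C(C)(C)C)C(=O)OC1)O[Si](C)(C)C(C)(C)C | intermediate
15 | acyl chloride of 14 (not isolated) | ClC(=O)[C@@](C)(O[Si](CC)(CC)CC)C[C@@H](C1=C(CO[Si](C)(C)C(C)(C)C)C(=O)OC1)O[Si](C)(C)C(C)(C)C | intermediate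
16 | (3S,5S)-5-[(tert-butyldimethylsilyl)oxy]-5-[4-({[tert-butyldimethylsilyl]oxy}methyl)-5-oxo-2,5-dihydrofuran-3-yl]-1-diazo-3-methyl-3-[(triethylsilyl)oxy]pentan-2-one | [N-]=[N+]=CC(=O)[C@@](C)(O[Si](CC)(CC)CC)C[C@@H](C1=C(CO[Si](C)(C)C(C)(C)C)C(=O)OC1)O[Si](C)(C)C(C)(C)C | intermediate
17 | (3E)-2-methylpenta-1,3-diene | C=C(C)/C=C/C | starting material
18 | (2S,4S)-4-[(tert-butyldimethylsilyl)oxy]-4-[4-({[tert-butyldimethylsilyl]oxy}methyl)-5-oxo-2,5-dihydrofuran-3-yl]-2-methyl-1-{(2S)-2-methyl-2-[(1E)-prop-1-en-1-yl]cyclopropyl}-2-[(triethylsilyl)oxy]butan-1-one, both epimers at the acyl-bearing ring carbon | C/C=C/[C@]1(C)CC1C(=O)[C@@](C)(O[Si](CC)(CC)CC)C[C@@H](C2=C(CO[Si](C)(C)C(C)(C)C)C(=O)OC2)O[Si](C)(C)C(C)(C)C | intermediate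
19 | (2S)-2-methyl-2-[(1E)-prop-1-en-1-yl]-2,3-dihydrofuran carrying at its 5-position the (2S,4S)-4-[(tert-butyldimethylsilyl)oxy]-4-[4-({[tert-butyldimethylsilyl]oxy}methyl)-5-oxo-2,5-dihydrofuran-3-yl]-2-[(triethylsilyl)oxy]butan-2-yl group | C/C=C/[C@]1(C)CC=C(O1)[C@@](C)(O[Si](CC)(CC)CC)C[C@@H](C2=C(CO[Si](C)(C)C(C)(C)C)C(=O)OC2)O[Si](C)(C)C(C)(C)C | intermediate
20 | methyl ketal of 19: 2-methoxytetrahydrofuran formed by addition of methanol across C1=C2, C4 S, both C1 epimers | C/C=C/[C@]1(C)CCC(OC)(O1)[C@@](C)(O[Si](CC)(CC)CC)C[C@@H](C2=C(CO[Si](C)(C)C(C)(C)C)C(=O)OC2)O[Si](C)(C)C(C)(C)C | intermediate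
21 | aldehyde from 20: the propenyl group on C4 replaced by CHO (C5), C4 S, both C1 epimers | O=C[C@]1(C)CCC(OC)(O1)[C@@](C)(O[Si](CC)(CC)CC)C[C@@H](C2=C(CO[Si](C)(C)C(C)(C)C)C(=O)OC2)O[Si](C)(C)C(C)(C)C | intermediate
22 | (2S)-2-formyl-2-methyl-2,3-dihydrofuran whose side chain carries the 2-(trimethylsilyloxy)furan derived from the butenolide (not isolated) | O=C[C@]1(C)CC=C(O1)[C@@](C)(O[Si](CC)(CC)CC)C[C@@H](c2coc(O[Si](C)(C)C)c2CO[Si](C)(C)C(C)(C)C)O[Si](C)(C)C(C)(C)C | intermediate
23 | macrocyclic aldol adduct: C5–C6 single bond, C5–OSiMe3, C6–H butenolide, C5 and C6 epimers (not isolated) | CC(C)(C)[Si](C)(C)OCC1=C2C(C(O[Si](C)(C)C)[C@]3(C)CC=C(O3)[C@@](C)(O[Si](CC)(CC)CC)C[C@@H]2O[Si](C)(C)C(C)(C)C)OC1=O | intermediate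
24 | (4S,8S,10S,5E)-macrocycle with the target skeleton, 8-O- and 13-O-tert-butyldimethylsilyl, 10-O-triethylsilyl | CC(C)(C)[Si](C)(C)OCC1=C2/C(=C\[C@]3(C)CC=C(O3)[C@@](C)(O[Si](CC)(CC)CC)C[C@@H]2O[Si](C)(C)C(C)(C)C)OC1=O | intermediate
25 | (4S,8S,10S,5E)-triol, the 8,13-di-O-deacetyl target | OCC1=C2/C(=C\[C@]3(C)CC=C(O3)[C@@](C)(O)C[C@@H]2O)OC1=O | intermediate
26 | CNP0144020.1, the (4S,8S,10S,5E)-8,13-diacetate | CC(=O)OCC1=C2/C(=C\[C@]3(C)CC=C(O3)[C@@](C)(O)C[C@@H]2OC(C)=O)OC1=O | target

**Step count.** Total: 18 steps. Longest linear sequence: 17 steps (1 → 5, then steps 6–18); 14 steps from citramalic acid 6.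

**Steps most likely to fail**

Step 16 (macrocyclisation). The medium-ring closure may lose to intermolecular aldol oligomerisation, and the furanolate may expel the C13 silyloxy group instead of the C5 one. The fallback sets out from 21 and replaces the kinetically controlled silyl-triflate aldol by a reversible, amine-catalysed Knoevenagel-type condensation under thermodynamic control (pyrrolidine, AcOH, 4 Å molecular sieves, MeCN, high dilution). Iminium activation of the C5 aldehyde and the dienolate of the butenolide should give the macrocyclic ylidene butenolide with the C1 ketal still in place, macrocyclic ketal F1. A separate silyl-triflate elimination of methanol (TMSOTf, iPr2NEt, CH2Cl2, 0 °C) then regenerates the enol ether, and the route is rejoined at 24.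

Step 12 (cyclopropanation). Facial selectivity of the carbene transfer may be poor with this hindered, chiral diazoketone, and intramolecular C–H insertion at C8 may compete. The fallback gives up catalyst control and sets out from 16 and 17. Rh2(OAc)4 with a large excess of the diene should give 18 together with its C4 epimer, cyclopropyl ketone F2. The mixture is taken through the nickel rearrangement (19 and dihydrofuran F3), ketalisation (20 and ketal F4) and ozonolysis (21 and aldehyde F5). The C4-epimeric aldehydes are separated by chromatography, and the route is rejoined at 21.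

Step 13 (key step). The C4 configuration may erode through π–σ–π face exchange in the allylnickel intermediate, or the butenolide may sequester the catalyst. The fallback sets out from 18 and uses a metal-free, stereoconvergent Cloke–Wilson rearrangement under chiral Brønsted acid catalysis: 3,3′-bis(2,4,6-triisopropylphenyl)-1,1′-binaphthyl-2,2′-diyl hydrogen phosphate (5 mol%, of the handedness that delivers 19), toluene, 4 Å molecular sieves, 23 °C. The acid opens the cyclopropane to an allyl cation–enol pair, the configuration at C4 is set afresh in the ion-pair closure by the chiral phosphate, and the route is rejoined at 19. No new compound arises.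

**Further compounds**

F1 | step 16 | macrocyclic C1 methyl ketal corresponding to 24 (both C1 epimers) | CC(C)(C)[Si](C)(C)OCC1=C2/C(=C\[C@]3(C)CCC(OC)(O3)[C@@](C)(O[Si](CC)(CC)CC)C[C@@H]2O[Si](C)(C)C(C)(C)C)OC1=O
F2 | step 12 | C4 epimer of 18, (2R)-cyclopropyl ketone | C/C=C/[C@@]1(C)CC1C(=O)[C@@](C)(O[Si](CC)(CC)CC)C[C@@H](C2=C(CO[Si](C)(C)C(C)(C)C)C(=O)OC2)O[Si](C)(C)C(C)(C)C
F3 | step 12 | C4 epimer of 19 | C/C=C/[C@@]1(C)CC=C(O1)[C@@](C)(O[Si](CC)(CC)CC)C[C@@H](C2=C(CO[Si](C)(C)C(C)(C)C)C(=O)OC2)O[Si](C)(C)C(C)(C)C
F4 | step 12 | C4 epimer of 20 | C/C=C/[C@@]1(C)CCC(OC)(O1)[C@@](C)(O[Si](CC)(CC)CC)C[C@@H](C2=C(CO[Si](C)(C)C(C)(C)C)C(=O)OC2)O[Si](C)(C)C(C)(C)C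
F5 | step 12 | C4 epimer of 21 | O=C[C@@]1(C)CCC(OC)(O1)[C@@](C)(O[Si](CC)(CC)CC)C[C@@H](C2=C(CO[Si](C)(C)C(C)(C)C)C(=O)OC2)O[Si](C)(C)C(C)(C)C
F0 | step 13 | none | none
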